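The data were computed for substances that don't exist, noise included.

4 questions stand on these flasks: 3 ask which form holds most of the L at the end, and one asks for D in north-east.

common to all: L 0.40 M

| flask | J | Q | remark | time |
|---|---|---|---|---|
| amber | 1.6 equiv | 0.50 equiv | run made earlier |  |
| ochre | 5 equiv | 0.50 equiv | run made earlier |  |
| north-east | 1.20 equiv | 0.500 equiv |  | 2.5 d |
| south-east | 1.50 equiv | 0.500 equiv |  | 2.5 d |
| south | 4.00 equiv | 0.500 equiv |  | 2.5 d |

| run | time / d | D / % |
|---|---|---|
| amber | 0.208 | 0.2 |
| amber | 0.500 | 1.4 |
| amber | 1.04 | 3.2 |
| amber | 2.50 | 7.9 |
| ochre | 0.625 | 9.0 |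
| ochre | 1.25 | 13.5 |
| ochre | 2.08 | 20.3 |
| ochre | 2.50 | 23.6 |

(scatter of a reading: 0.5 percentage points)

* which of these holds the largest part of the L at the end of north-east (D / G / L)
* which of these holds the largest part of the L at the end of south-east (D / G / L)
* which of these holds the largest part of the L at the end of south (D / G / L)
* D at the end of north-east, in percent of the L charged



Amber looks nearly the same as north-east: L and Q are charged alike, and the difference is J, 1.6 equiv against 1.20 equiv. Amber and ochre are both read at 2.50 d, so dividing ochre's last D by amber's makes time drop out, and set against the ratio of J charges it leaves an apparent order in J, read off these two scattered readings, of 0.960.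

The reckoning here adds a supposition: the two sites of L exchange alike, a statistical distribution. With p the fraction of sites exchanged, D is p squared, L is the square of one minus p, and G is two p times one minus p. G over L is then two p over one minus p, again free of time, and it passes unity when p reaches a third. D then stands at 11.1%, the crossover share: the D at which, on this supposition, G overtakes L.

Amber's 7.9% lies below it, so L should still lead there. North-east, with less J, should stand lower still: the order gives D 5.99%, and south-east 7.43%, both below the crossover. South gets 19.0%, above it. This reckoning therefore commits to L, L and G.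

The forecast differs, naming G, G and G, with D in north-east at 3.5% (range 1.5% to 6%), on the ground that “A small L-dominated pre-equilibrium would give a much steeper J dependence, so G should dominate.”

The flasks give L, L and G, with D in north-east at 5.00%.

    L + J ⇌ Q + G (K = 0.120, k = 0.00210 M⁻¹ min⁻¹)
    G + J ⇌ Q + D (K = 0.0260, k = 0.00260 M⁻¹ min⁻¹)
    Q → X (k = 8.10 × 10⁻⁴ min⁻¹)
    J → E (k = 3.60 × 10⁻⁶ min⁻¹)

North-east has not come to rest at 2.50 d. Its D lies below the crossover, and L at 59.6% leads G at 35.4%; the supposition of like sites, applied to the square root of that D, reckons L 60.3% and G 34.7%. Left to 25.0 d, ten times as long, D reaches 25.9%, past the crossover, and G holds 51.0% against L at 23.1%, with J down to 10.4% of its charge.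

In a flask like north-east but with 2.00 equiv of J, read at the same time, the order gives D 9.79%, still below the crossover, so L should lead. That flask computes to D 9.29%, with L at 47.3% ahead of G at 43.4%.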